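**Series waits.** If each catalyst turn is two waits in series, one shrinking as c(coupling partner) rises and one that does not, then the times add, and the order in c(coupling partner) equals the first wait's share of the turn.

| flask | substrate | coupling partner | free catalyst | time |
|---|---|---|---|---|
| theta | 0.250 M | 0.625 M | 0.00130 M |  |
| beta | 0.250 M | 0.310 M | 0.00130 M |  |
| eta | 0.250 M | 0.625 M | 0.00190 M |  |
| zeta | 0.620 M | 0.625 M | 0.00130 M | 27 h |

| run | time / h | [target] / M |
|---|---|---|
| theta run | 1.1 | 0.0092 |
| theta run | 1.7 | 0.0126 |
| theta run | 2.7 | 0.0183 |
| theta run | 4.3 | 0.0304 |
| theta run | 6.8 | 0.0435 |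
| theta run | 11 | 0.0606 |
| theta run | 17 | 0.0773 |
| theta run | 27 | 0.0914 |
| beta run | 1.1 | 0.0057 |
| beta run | 1.7 | 0.0094 |
| beta run | 2.7 | 0.0147 |
| beta run | 4.3 | 0.0227 |
| beta run | 6.8 | 0.0331 |
| beta run | 11 | 0.0513 |
| beta run | 17 | 0.0649 |
| beta run | 27 | 0.0812 |
| eta run | 1.1 | 0.0128 |
| eta run | 1.7 | 0.0183 |
| eta run | 2.7 | 0.0278 |
| eta run | 4.3 | 0.0425 |
| eta run | 6.8 | 0.0607 |
| eta run | 11 | 0.0837 |
| eta run | 17 | 0.1029 |
| eta run | 27 | 0.1109 |

(each reading ± 8 × 10⁻⁴ M)

- apparent order in [coupling partner] of the starting rate, round the charge of the theta run (the rate where two percent of its substrate have turned into target)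
- apparent order in [free catalyst] of the starting rate, round the charge of the theta run (the rate where two percent of its substrate have turned into target)
- target in the zeta run at 27 h, as a share of the substrate charged

- Overall: substrate + coupling partner -> target, with free catalyst as catalyst.
- Constant volume, constant temperature.
- An order is taken over about fifteen percent of the charge, up and down.

**First way.** For my reading of each starting rate, I divide the summed target readings up to 4.3 h by the summed clock times: 0.00719 M/h in the theta run and 0.00536 M/h in the beta run, a ratio of 0.745. The straight chord between the two partner charges gives an order of 0.420.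

**Second way.** Writing reciprocal rate as a constant plus a term in 1/c(coupling partner), the same ratio gives the partner share, the first wait's fraction of the turn at the theta charge: 0.337. The ways part. At the beta charge, the share is 0.507, and the chord lies between the two shares, lower than 0.507 and higher than 0.337. The chord is a mean over a factor of 2.02 in the charge, so I take the partner share, which belongs to the theta charge. For the catalyst, the same reading gives 0.0103 M/h in the eta run, a ratio of 1.44 to the theta run and an order of 0.958.

**Zeta estimate.** Substrate is the limiting reagent in the zeta run: 0.620 M is less than 0.625 M. I assume the other wait scales as 1/c(substrate). The partner share then puts the zeta starting rate at 0.0119 M/h.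

My yardstick is starting rate times 27 h over substrate charge. It reads 0.579 for beta, 0.777 for theta and 1.12 for eta. Their shares of substrate as target at that time rise in the same order: 32.5%, 36.6%, 44.4%. Zeta's yardstick is 0.518, lower than beta's, so I estimate the zeta share below 32.5%.

**The forecast.** It gives 0.45 for the partner, 1 for the catalyst and 27% for zeta, and it warns: “No run varies substrate, so zeta is uncertain”. Its partner order is higher than my share, and its zeta value stands below the beta share.

**The flask.** The orders come out at 0.32 for the partner, against my share of 0.337, and 1.0 for the catalyst. The zeta run reaches 27.1%, while the fit with main steps alone gives 37.2%.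

    free catalyst + substrate → loaded catalyst + by-product (36.36 /M/h)
    loaded catalyst + coupling partner → target + free catalyst (30.46 /M/h)
    target + coupling partner → side product (0.02952 /M/h)
    target → decomposed product (0.02232 /h)

The partner share puts the zeta start at 0.0119 M/h, and the zeta run holds 0.168 M of target at 27 h, so its mean rate of 0.00622 M/h is half that estimated start.

All runs are calculated for substances that don't exist; the scatter is artificial.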